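## Structural features

- The target is a dihydrochalcone: two benzene rings joined by a saturated chain C(=O)–CH2–CH2. The carbonyl carbon is bonded to C1' of ring A and the terminal CH2 to C1 of ring B.
- Ring A is an acylphloroglucinol with hydroxyls on C2', C4' and C6' and a prenyl group on C3'; only C5' is unsubstituted.
- Ring B is a catechol (hydroxyls on C3 and C4) with a prenyl group on C5.
- There is no stereocentre and no ring other than the two arenes.
- The fragile groups are the two trisubstituted prenyl alkenes, each ortho to a phenol. Acid closes them to 2,2-dimethylchromans and catalytic hydrogenation saturates them. The catechol is air-sensitive in base, and a phloroglucinol is an ambident C/O nucleophile that over-alkylates.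
- The real difficulty is regiochemical and chemoselective:
  - exactly one C-prenyl group on ring A;
  - a prenyl group on C5 of ring B, which is not its most nucleophilic carbon;
  - an aryl ketone bond made without Friedel–Crafts acid;
  - a saturated chain obtained without touching the prenyl alkenes.
- The feature the key step exploits: the ketone carbon and C1'–C6' of ring A form a chain of alternating oxygenated carbons (C=O, C2'–O, C4'–O, C6'–O). Ring A is the enol form of a folded 3,5,7-trioxo acid, and C3' sits between two oxygen-bearing carbons exactly as C3 of a 4-hydroxy-2-pyrone does.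

## Logic of the disconnections

In one sentence: ring A is neither acylated nor prenylated as an arene; it is created late, by ring opening and Claisen recyclisation of the 3-prenyl-6-(acylmethyl)-4-hydroxy-2-pyrone 9.

**12 ⇒ 11.** The two acetal O–CH2 bonds on O3 and O4 of ring B are cut. The catechol must be masked against the carbanion and methoxide chemistry before it. The forward step must free two phenols without acid damage to the two ortho-prenyl phenol units.

**11 ⇒ 10 ⇒ 9 (key).**
- Cut: the ring A bond C1'–C2', where C2' is the hydroxylated carbon next to the prenylated C3'. This gives the open-chain 2-prenyl-3,5,7-trioxo ester 10, which is the methanolysis product of the pyrone 9.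
- Mapping: pyrone C2, C3, C4, C5 and C6 of 9 become C2', C3', C4', C5' and C6' of 11. The exocyclic CH2 becomes C1', and the pyrone ring oxygen becomes the C6' hydroxyl oxygen.
- Gain: an aromatic ring with five substituents is traded for a monocyclic lactone in which the prenyl group already sits on the right carbon and the future aryl ketone bond already exists.
- Demand: the forward step must close by Claisen condensation (chain C6 onto C1) and not by an aldol pathway.

**9 ⇒ 7 + 5 (via 8).** The bond between the exocyclic CH2 of the pyrone and the ketone carbon is cut; this is the future C1'–C(=O) bond. It splits the molecule convergently into a ring A precursor and a ring B precursor. The forward step needs a carbanion on the 6-methyl group of 7 and its acylation by an enolisable ester.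

**7 ⇒ 6.** The C3–CH2 bond to the prenyl group is cut. Compound 6 is a commodity chemical whose only nucleophilic carbon is C3. The forward step must be mono-selective, C-selective and must deliver the linear prenyl isomer.

**5 ⇒ 4.** The Cα–Cβ double bond is reintroduced (functional group interconversion). The forward step must reduce an aryl-conjugated enoate and leave the isolated prenyl alkene.

**4 ⇒ 3.** The C5–CH2 bond of the ring B prenyl group is cut to an aryl bromide. The halogen marks C5 from the first compound on, so no regiochemical decision is made on the catechol. The forward step must transfer the prenyl group without allylic transposition.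

**3 ⇒ 2 ⇒ 1.** The alkene of 3 is cut to an aldehyde (olefination), and the two MOM ethers of 2 are cut to the free catechol 1.

## Other disconnections considered

**Alternative 1: Claisen–Schmidt condensation (the first that comes to mind).**
- Cut: the Cα–Cβ bond of the chain, as the enone of a chalcone.
- Forward key step: aldol condensation of 1-[2-hydroxy-4,6-bis(methoxymethoxy)-3-(3-methylbut-2-en-1-yl)phenyl]ethan-1-one A1 with 3,4-bis(methoxymethoxy)-5-(3-methylbut-2-en-1-yl)benzaldehyde A2. This gives the chalcone (E)-3-[3,4-bis(methoxymethoxy)-5-(3-methylbut-2-en-1-yl)phenyl]-1-[2-hydroxy-4,6-bis(methoxymethoxy)-3-(3-methylbut-2-en-1-yl)phenyl]prop-2-en-1-one A3, which is then reduced at the enone and deprotected.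
- Why the chosen plan is preferred: A1 requires mono-C-prenylation of a phloroacetophenone, where C- versus O-alkylation and mono- versus bis-alkylation are hard to control and three hydroxyls must be differentiated. A3 places an enone next to a 2'-hydroxyl, which invites flavanone closure. Its reduction must be selective against two prenyl alkenes. The chosen plan builds ring A with the prenyl group already in place and never forms the enone.

**Alternative 2: late double C-prenylation (the presumed biosynthetic order).**
- Cut: both aryl–CH2 bonds of the prenyl groups.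
- Forward key step: twofold prenylation of 3-(3,4-dihydroxyphenyl)-1-(2,4,6-trihydroxyphenyl)propan-1-one A4 with a prenyl electrophile.
- Why the chosen plan is preferred: A4 offers five oxygen and five carbon nucleophilic sites. On ring B the position para to the C3 hydroxyl is expected to be more nucleophilic than C5, and acid-promoted variants would cyclise the products to chromans. One step would be paid for with a statistical mixture. The chosen plan fixes both sites by construction (bromine on ring B, pyrone C3 for ring A).

**Alternative 3: double aromatic Claisen rearrangement.**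
- Cut: the same two aryl–CH2 bonds, but intramolecularly.
- Forward key step: a twofold [3,3] shift of the bis(1,1-dimethylallyl) ether 1-[2,6-dihydroxy-4-(2-methylbut-3-en-2-yloxy)phenyl]-3-[3-(methoxymethoxy)-4-(2-methylbut-3-en-2-yloxy)phenyl]propan-1-one A5, moving the allyl groups from O4' to C3' and from O4 to C5.
- Why the chosen plan is preferred: the regiochemistry of the shift is sound, but A5 requires O4 to be told apart from O3 on a catechol with no electronic bias, and O4' from O2'/O6'. Each tertiary ether costs an etherification and a semi-reduction. That is clearly longer than the eight steps of the chosen plan.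

Key step: step 7

Remark: compounds 1 and 6 and the reagents listed under "Reagents that add atoms" are taken as purchased. Positions 3' and 5' of ring A are equivalent until the prenyl group is present, so the pyrone-derived ring can give only one regioisomer.

## Route

Step 1
Reactants: 1 3-bromo-4,5-dihydroxybenzaldehyde
Product: 2 3-bromo-4,5-bis(methoxymethoxy)benzaldehyde
Conditions: MOMCl (3 equiv), i-Pr2NEt (4 equiv), CH2Cl2, 0 °C to rt
Reagents that add atoms: chloromethyl methyl ether, COCCl
Why: Williamson-type O-alkylation of both phenols by the reactive α-chloro ether; the MOM acetals should survive the carbanion, magnesium and methoxide steps and come off last under mild acid.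

Step 2
Reactants: 2 3-bromo-4,5-bis(methoxymethoxy)benzaldehyde
Product: 3 methyl (E)-3-[3-bromo-4,5-bis(methoxymethoxy)phenyl]prop-2-enoate
Conditions: (MeO)2P(O)CH2CO2Me (1.2 equiv), NaH (1.2 equiv), THF, 0 °C to rt
Reagents that add atoms: trimethyl phosphonoacetate, COC(=O)CP(=O)(OC)OC
Why: Horner–Wadsworth–Emmons olefination of a non-enolisable aryl aldehyde, expected to be E-selective; the geometry is of no consequence because the alkene is reduced in step 4.

Step 3
Reactants: 3 methyl (E)-3-[3-bromo-4,5-bis(methoxymethoxy)phenyl]prop-2-enoate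
Product: 4 methyl (E)-3-[3,4-bis(methoxymethoxy)-5-(3-methylbut-2-en-1-yl)phenyl]prop-2-enoate
Conditions: Bu3SnCH2CH=CMe2 (1.5 equiv), Pd(PPh3)4 (5 mol %), DMF, 95 °C, argon
Reagents that add atoms: tributyl(3-methylbut-2-en-1-yl)stannane, CCCC[Sn](CCCC)(CCCC)CC=C(C)C
Why: Stille coupling; oxidative addition of zerovalent palladium into the aryl bromide, transmetalation of the allylic stannane and reductive elimination at the less hindered primary allyl terminus should give the linear prenyl group. The bromine carried from 1 fixes the site as C5 of ring B, and the ester and acetals are inert.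

Step 4
Reactants: 4 methyl (E)-3-[3,4-bis(methoxymethoxy)-5-(3-methylbut-2-en-1-yl)phenyl]prop-2-enoate
Product: 5 methyl 3-[3,4-bis(methoxymethoxy)-5-(3-methylbut-2-en-1-yl)phenyl]propanoate
Conditions: Mg turnings (10 equiv), MeOH, 0 °C to rt; aq. NH4Cl
Reagents that add atoms: none
Why: Dissolving-metal conjugate reduction; only the aryl-conjugated enoate accepts an electron from magnesium, so the isolated trisubstituted prenyl alkene and the acetals should be untouched, and methanol as solvent keeps the methyl ester.

Step 5
Reactants: 6 4-hydroxy-6-methyl-2H-pyran-2-one (triacetic acid lactone)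
Product: 7 4-hydroxy-6-methyl-3-(3-methylbut-2-en-1-yl)-2H-pyran-2-one
Conditions: 6 (1.3 equiv), t-BuOCO2CMe2CH=CH2 (1.0 equiv, slow addition), Pd(PPh3)4 (5 mol %), THF, 50 °C
Reagents that add atoms: tert-butyl 2-methylbut-3-en-2-yl carbonate, CC(C)(C)OC(=O)OC(C)(C)C=C
Why: Tsuji–Trost allylation; zerovalent palladium ionises the carbonate to the 1,1-dimethyl-π-allyl complex, CO2 and tert-butoxide, which deprotonates the acidic pyrone, and the soft C3 carbon attacks the unsubstituted allyl terminus to give the linear prenyl group. Any 4-O-prenyl ether is a vinylogous ester that re-ionises under the catalyst, so C-alkylation is the thermodynamic outcome; excess 6 and slow addition hold back a second alkylation.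

Step 6
Reactants: 7 4-hydroxy-6-methyl-3-(3-methylbut-2-en-1-yl)-2H-pyran-2-one; 5 methyl 3-[3,4-bis(methoxymethoxy)-5-(3-methylbut-2-en-1-yl)phenyl]propanoate
Product: 9 6-{4-[3,4-bis(methoxymethoxy)-5-(3-methylbut-2-en-1-yl)phenyl]-2-oxobutyl}-4-hydroxy-3-(3-methylbut-2-en-1-yl)-2H-pyran-2-one, via dilithiated pyrone 8 (not isolated)
Conditions: 7 (2.2 equiv), LiN(i-Pr)2 (4.4 equiv), THF–DMPU, −78 to −30 °C; then 5 (1.0 equiv), −78 to 0 °C; 1 M HCl to pH 3 at 0 °C
Reagents that add atoms: none
Why: Claisen acylation of a 1,3-dicarbonyl-type dianion; after the 4-hydroxyl, the vinylogous 6-methyl group is deprotonated and the resulting carbanion 8 attacks the ester carbonyl, the second equivalent of 8 absorbing the acidic proton of the product. The prenyl group blocks C3, the other carbon that shares the charge, and unreacted 7 is recovered.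

Step 7
Reactants: 9 6-{4-[3,4-bis(methoxymethoxy)-5-(3-methylbut-2-en-1-yl)phenyl]-2-oxobutyl}-4-hydroxy-3-(3-methylbut-2-en-1-yl)-2H-pyran-2-one
Product: 11 3-[3,4-bis(methoxymethoxy)-5-(3-methylbut-2-en-1-yl)phenyl]-1-[2,4,6-trihydroxy-3-(3-methylbut-2-en-1-yl)phenyl]propan-1-one, via open-chain triketo ester 10 (not isolated)
Conditions: Mg(OMe)2 (8 equiv), MeOH, 65 °C, argon; then 0.5 M HCl to pH 3 at 0 °C
Reagents that add atoms: none
Why: Methoxide adds to the lactone carbonyl of 9 and the ring opens to the methyl 2-prenyl-3,5,7-trioxo ester 10, held as its magnesium polyenolate chelate; chain carbon C6, the central carbon of the C5/C7 diketonate, then attacks the ester carbonyl C1 in a Dieckmann-type Claisen condensation, a 6-(enolexo)-exo-trig closure, methoxide leaves, and the 2-acylcyclohexane-1,3,5-trione tautomerises to the phloroglucinol. The closest known reaction type is the magnesium methoxide recyclisation of 6-(acylmethyl)-4-hydroxy-2-pyrones to acylphloroglucinols, the laboratory counterpart of the chalcone synthase cyclisation. No stereocentre is formed; the C2 centre of 10 is lost on aromatisation. The selectivity needed is Claisen closure (C6 onto C1) over aldol closure (C2 onto C7, or C8 onto C3). The prenyl group on C2 makes the C2-to-C7 aldol adduct a quaternary, non-aromatisable species that can only revert; C8 is the least acidic position of the chelated polyenolate; and relactonisation only returns 9, so the aromatic phenolate is the one irreversible exit. Because the prenyl group rides on C2 of the chain, it arrives on C3' between two hydroxyls without any alkylation of a phloroglucinol. The aryl–ketone bond is already in place, and the acetals and both alkenes are inert to methoxide.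

Step 8
Reactants: 11 3-[3,4-bis(methoxymethoxy)-5-(3-methylbut-2-en-1-yl)phenyl]-1-[2,4,6-trihydroxy-3-(3-methylbut-2-en-1-yl)phenyl]propan-1-one
Product: 12 3-[3,4-dihydroxy-5-(3-methylbut-2-en-1-yl)phenyl]-1-[2,4,6-trihydroxy-3-(3-methylbut-2-en-1-yl)phenyl]propan-1-one (2',4',6',3,4-pentahydroxy-3',5-diprenyldihydrochalcone)
Conditions: 3 M HCl, MeOH–H2O, 25–40 °C, argon, stopped at full conversion
Reagents that add atoms: none
Why: Acid-catalysed transacetalisation of the two aryl MOM ethers to methanol, a standard last step for prenylated polyphenols; near room temperature acetal cleavage should outrun protonation of the trisubstituted alkenes, which limits chroman formation.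

## Compound list

1 | 3-bromo-4,5-dihydroxybenzaldehyde | O=Cc1cc(O)c(O)c(Br)c1 | starting material
2 | 3-bromo-4,5-bis(methoxymethoxy)benzaldehyde | O=Cc1cc(OCOC)c(OCOC)c(Br)c1 | intermediate
3 | methyl (E)-3-[3-bromo-4,5-bis(methoxymethoxy)phenyl]prop-2-enoate | COC(=O)/C=C/c1cc(OCOC)c(OCOC)c(Br)c1 | intermediate
4 | methyl (E)-3-[3,4-bis(methoxymethoxy)-5-(3-methylbut-2-en-1-yl)phenyl]prop-2-enoate | COC(=O)/C=C/c1cc(OCOC)c(OCOC)c(CC=C(C)C)c1 | intermediate
5 | methyl 3-[3,4-bis(methoxymethoxy)-5-(3-methylbut-2-en-1-yl)phenyl]propanoate | COC(=O)CCc1cc(OCOC)c(OCOC)c(CC=C(C)C)c1 | intermediate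
6 | 4-hydroxy-6-methyl-2H-pyran-2-one | CC1=CC(O)=CC(=O)O1 | starting material
7 | 4-hydroxy-6-methyl-3-(3-methylbut-2-en-1-yl)-2H-pyran-2-one | CC1=CC(O)=C(CC=C(C)C)C(=O)O1 | intermediate
8 | dilithium salt of 7 (4-oxide, 6-methylene carbanion) | [Li+].[Li+].[CH2-]C1=CC([O-])=C(CC=C(C)C)C(=O)O1 | intermediate
9 | 6-{4-[3,4-bis(methoxymethoxy)-5-(3-methylbut-2-en-1-yl)phenyl]-2-oxobutyl}-4-hydroxy-3-(3-methylbut-2-en-1-yl)-2H-pyran-2-one | COCOc1cc(CCC(=O)CC2=CC(O)=C(CC=C(C)C)C(=O)O2)cc(CC=C(C)C)c1OCOC | intermediate
10 | methyl 9-[3,4-bis(methoxymethoxy)-5-(3-methylbut-2-en-1-yl)phenyl]-2-(3-methylbut-2-en-1-yl)-3,5,7-trioxononanoate (present as its magnesium enolate; C2 configuration undefined and lost in the next event) | COC(=O)C(CC=C(C)C)C(=O)CC(=O)CC(=O)CCc1cc(OCOC)c(OCOC)c(CC=C(C)C)c1 | intermediate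
11 | 3-[3,4-bis(methoxymethoxy)-5-(3-methylbut-2-en-1-yl)phenyl]-1-[2,4,6-trihydroxy-3-(3-methylbut-2-en-1-yl)phenyl]propan-1-one | COCOc1cc(CCC(=O)c2c(O)cc(O)c(CC=C(C)C)c2O)cc(CC=C(C)C)c1OCOC | intermediate
12 | 3-[3,4-dihydroxy-5-(3-methylbut-2-en-1-yl)phenyl]-1-[2,4,6-trihydroxy-3-(3-methylbut-2-en-1-yl)phenyl]propan-1-one | CC(C)=CCc1cc(CCC(=O)c2c(O)cc(O)c(CC=C(C)C)c2O)cc(O)c1O | target

## Step count and least certain steps

Total step count: 8. Longest linear sequence: 7 (steps 1, 2, 3, 4, 6, 7, 8); step 5 is a one-step branch.

**Step 7 (key step).** The mode of ring closure may go astray. The ester carbon lies next to the substituted C2, which slows the Claisen attack. An aldol closure of the terminal methylene C8 onto C3, or methoxide-induced retro-Claisen cleavage of the polyketone chain, could then compete, or the pyrone could simply fail to open.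

Fallback, from 5 back to the route at 12, by directed metalation with no polyketide cyclisation:
- 5 is converted with MeNHOMe·HCl and i-PrMgCl into N-methoxy-N-methyl-3-[3,4-bis(methoxymethoxy)-5-(3-methylbut-2-en-1-yl)phenyl]propanamide F1.
- Phloroglucinol is protected with MOMCl and i-Pr2NEt as 1,3,5-tris(methoxymethoxy)benzene F2.
- F2 is lithiated between two acetal oxygens with n-BuLi and alkylated with prenyl bromide in the presence of CuBr·SMe2 to give 1,3,5-tris(methoxymethoxy)-2-(3-methylbut-2-en-1-yl)benzene F3.
- F3 is lithiated again (n-BuLi, TMEDA) and the aryllithium is acylated by F1. This gives 3-[3,4-bis(methoxymethoxy)-5-(3-methylbut-2-en-1-yl)phenyl]-1-[2,4,6-tris(methoxymethoxy)-3-(3-methylbut-2-en-1-yl)phenyl]propan-1-one F4.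
- Treatment of F4 with HCl in MeOH releases 12.

**Step 6.** Proton transfer from the enolisable ester to the carbanion may quench the dianion before acylation. The product also consumes base, so conversion may stall.

Fallback, from 5 back to the route at 9, replacing acylation by aldol addition and oxidation:
- 5 is reduced with i-Bu2AlH at −78 °C to 3-[3,4-bis(methoxymethoxy)-5-(3-methylbut-2-en-1-yl)phenyl]propanal F5.
- The dianion 8 adds to F5 to give racemic 6-{4-[3,4-bis(methoxymethoxy)-5-(3-methylbut-2-en-1-yl)phenyl]-2-hydroxybutyl}-4-hydroxy-3-(3-methylbut-2-en-1-yl)-2H-pyran-2-one F6.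
- Oxidation of F6 with Dess–Martin periodinane removes the carbinol centre and gives 9.

**Step 5.** Three things may go wrong: a second alkylation at C3 (quaternisation), attack at the tertiary allyl terminus (reverse prenyl group), or persistent O-alkylation.

Fallback, from 6 back to the route at 7, by intramolecular delivery:
- Mitsunobu etherification of 6 with allyl alcohol (PPh3, diisopropyl azodicarboxylate) gives 6-methyl-4-(prop-2-en-1-yloxy)-2H-pyran-2-one F7.
- Thermal Claisen rearrangement of F7 in toluene at 110–140 °C places exactly one allyl group on C3, giving 4-hydroxy-6-methyl-3-(prop-2-en-1-yl)-2H-pyran-2-one F8.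
- Cross-metathesis of F8 with 2-methylbut-2-ene and second-generation Grubbs catalyst gives 7.

**Step 3.** Allylic transposition during transmetalation or reductive elimination may give the 1,1-dimethylallyl isomer. Oxidative addition into the hindered, electron-rich bromide may also be slow.

Fallback, from 3 back to the route at 5, using a symmetrical allyl group and metathesis:
- Stille coupling of 3 with allyltributylstannane and Pd(PPh3)4 gives methyl (E)-3-[4,5-bis(methoxymethoxy)-3-(prop-2-en-1-yl)phenyl]prop-2-enoate F9.
- Mg in MeOH reduces F9 to methyl 3-[4,5-bis(methoxymethoxy)-3-(prop-2-en-1-yl)phenyl]propanoate F10.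
- Cross-metathesis of F10 with 2-methylbut-2-ene and second-generation Grubbs catalyst gives 5.

**Step 8.** Acid-catalysed addition of a neighbouring phenol to a prenyl alkene (chroman ring closure) may compete with acetal cleavage.

Fallback, from 1 back to the route at 12, with silyl protection so that no acid step follows prenylation:
- 1 is silylated with t-BuMe2SiCl and imidazole to 3-bromo-4,5-bis[(tert-butyldimethylsilyl)oxy]benzaldehyde F11.
- Horner–Wadsworth–Emmons olefination gives methyl (E)-3-{3-bromo-4,5-bis[(tert-butyldimethylsilyl)oxy]phenyl}prop-2-enoate F12.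
- Stille prenylation gives methyl (E)-3-{3,4-bis[(tert-butyldimethylsilyl)oxy]-5-(3-methylbut-2-en-1-yl)phenyl}prop-2-enoate F13.
- Conjugate reduction with catalytic [(Ph3P)CuH]6 and polymethylhydrosiloxane (not Mg in MeOH, which would desilylate) gives methyl 3-{3,4-bis[(tert-butyldimethylsilyl)oxy]-5-(3-methylbut-2-en-1-yl)phenyl}propanoate F14.
- Acylation of the dianion 8 with F14 gives 6-(4-{3,4-bis[(tert-butyldimethylsilyl)oxy]-5-(3-methylbut-2-en-1-yl)phenyl}-2-oxobutyl)-4-hydroxy-3-(3-methylbut-2-en-1-yl)-2H-pyran-2-one F15.
- The Mg(OMe)2/MeOH treatment of step 7 applied to F15 should both close ring A and methanolyse the two aryl silyl ethers, giving 12 directly.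

## Further compounds

F1 | step 7 | N-methoxy-N-methyl-3-[3,4-bis(methoxymethoxy)-5-(3-methylbut-2-en-1-yl)phenyl]propanamide | CON(C)C(=O)CCc1cc(OCOC)c(OCOC)c(CC=C(C)C)c1
F2 | step 7 | 1,3,5-tris(methoxymethoxy)benzene | COCOc1cc(OCOC)cc(OCOC)c1
F3 | step 7 | 1,3,5-tris(methoxymethoxy)-2-(3-methylbut-2-en-1-yl)benzene | COCOc1cc(OCOC)c(CC=C(C)C)c(OCOC)c1
F4 | step 7 | 3-[3,4-bis(methoxymethoxy)-5-(3-methylbut-2-en-1-yl)phenyl]-1-[2,4,6-tris(methoxymethoxy)-3-(3-methylbut-2-en-1-yl)phenyl]propan-1-one | COCOc1cc(CCC(=O)c2c(OCOC)cc(OCOC)c(CC=C(C)C)c2OCOC)cc(CC=C(C)C)c1OCOC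
F5 | step 6 | 3-[3,4-bis(methoxymethoxy)-5-(3-methylbut-2-en-1-yl)phenyl]propanal | O=CCCc1cc(OCOC)c(OCOC)c(CC=C(C)C)c1
F6 | step 6 | 6-{4-[3,4-bis(methoxymethoxy)-5-(3-methylbut-2-en-1-yl)phenyl]-2-hydroxybutyl}-4-hydroxy-3-(3-methylbut-2-en-1-yl)-2H-pyran-2-one (racemic) | COCOc1cc(CCC(O)CC2=CC(O)=C(CC=C(C)C)C(=O)O2)cc(CC=C(C)C)c1OCOC
F7 | step 5 | 6-methyl-4-(prop-2-en-1-yloxy)-2H-pyran-2-one | CC1=CC(OCC=C)=CC(=O)O1
F8 | step 5 | 4-hydroxy-6-methyl-3-(prop-2-en-1-yl)-2H-pyran-2-one | CC1=CC(O)=C(CC=C)C(=O)O1
F9 | step 3 | methyl (E)-3-[4,5-bis(methoxymethoxy)-3-(prop-2-en-1-yl)phenyl]prop-2-enoate | COC(=O)/C=C/c1cc(OCOC)c(OCOC)c(CC=C)c1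
F10 | step 3 | methyl 3-[4,5-bis(methoxymethoxy)-3-(prop-2-en-1-yl)phenyl]propanoate | COC(=O)CCc1cc(OCOC)c(OCOC)c(CC=C)c1
F11 | step 8 | 3-bromo-4,5-bis[(tert-butyldimethylsilyl)oxy]benzaldehyde | O=Cc1cc(O[Si](C)(C)C(C)(C)C)c(O[Si](C)(C)C(C)(C)C)c(Br)c1
F12 | step 8 | methyl (E)-3-{3-bromo-4,5-bis[(tert-butyldimethylsilyl)oxy]phenyl}prop-2-enoate | COC(=O)/C=C/c1cc(O[Si](C)(C)C(C)(C)C)c(O[Si](C)(C)C(C)(C)C)c(Br)c1
F13 | step 8 | methyl (E)-3-{3,4-bis[(tert-butyldimethylsilyl)oxy]-5-(3-methylbut-2-en-1-yl)phenyl}prop-2-enoate | COC(=O)/C=C/c1cc(O[Si](C)(C)C(C)(C)C)c(O[Si](C)(C)C(C)(C)C)c(CC=C(C)C)c1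
F14 | step 8 | methyl 3-{3,4-bis[(tert-butyldimethylsilyl)oxy]-5-(3-methylbut-2-en-1-yl)phenyl}propanoate | COC(=O)CCc1cc(O[Si](C)(C)C(C)(C)C)c(O[Si](C)(C)C(C)(C)C)c(CC=C(C)C)c1
F15 | step 8 | 6-(4-{3,4-bis[(tert-butyldimethylsilyl)oxy]-5-(3-methylbut-2-en-1-yl)phenyl}-2-oxobutyl)-4-hydroxy-3-(3-methylbut-2-en-1-yl)-2H-pyran-2-one | CC(C)=CCC1=C(O)C=C(CC(=O)CCc2cc(O[Si](C)(C)C(C)(C)C)c(O[Si](C)(C)C(C)(C)C)c(CC=C(C)C)c2)OC1=O
A1 | alternative 1 | 1-[2-hydroxy-4,6-bis(methoxymethoxy)-3-(3-methylbut-2-en-1-yl)phenyl]ethan-1-one | CC(=O)c1c(O)c(CC=C(C)C)c(OCOC)cc1OCOC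
A2 | alternative 1 | 3,4-bis(methoxymethoxy)-5-(3-methylbut-2-en-1-yl)benzaldehyde | O=Cc1cc(OCOC)c(OCOC)c(CC=C(C)C)c1
A3 | alternative 1 | (E)-3-[3,4-bis(methoxymethoxy)-5-(3-methylbut-2-en-1-yl)phenyl]-1-[2-hydroxy-4,6-bis(methoxymethoxy)-3-(3-methylbut-2-en-1-yl)phenyl]prop-2-en-1-one | COCOc1cc(/C=C/C(=O)c2c(O)c(CC=C(C)C)c(OCOC)cc2OCOC)cc(CC=C(C)C)c1OCOC
A4 | alternative 2 | 3-(3,4-dihydroxyphenyl)-1-(2,4,6-trihydroxyphenyl)propan-1-one | O=C(CCc1ccc(O)c(O)c1)c1c(O)cc(O)cc1O
A5 | alternative 3 | 1-[2,6-dihydroxy-4-(2-methylbut-3-en-2-yloxy)phenyl]-3-[3-(methoxymethoxy)-4-(2-methylbut-3-en-2-yloxy)phenyl]propan-1-one | C=CC(C)(C)Oc1cc(O)c(C(=O)CCc2ccc(OC(C)(C)C=C)c(OCOC)c2)c(O)c1
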